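## The problem

Curlignan (19) is a 2,3-dihydrobenzofuran neolignan. Ring A is a methyl benzoate (CO2Me at C5, OMe at C7) fused through C3a and C7a to the five-membered ring O1–C2–C3. C2 carries the 4-hydroxy-3-methoxyphenyl ring B and C3 a hydroxymethyl group.

- **Stereocentres.** The two adjacent centres are C2 (S) and C3 (R), trans across the heterocycle. C2 is an aryl ether carbon, benzylic to a para-hydroxyphenyl ring, and can ionise reversibly, so C3 can dictate its configuration. C3 is an ordinary carbon centre: it must be set absolutely and cannot be corrected later.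
- **Sensitive groups.** The methyl ester limits the use of strong hydride donors and hydroxide. The ring B phenol is easily oxidised. The O1–C2 bond is open to hydrogenolysis, acid and oxidants. The heterocycle should therefore be closed late and under mild conditions.
- **Enabling feature.** C2 is benzylic to ring B and para to its hydroxyl group, so two-electron oxidation of a C2 methylene gives a para-quinone methide. The oxygen on C7a sits where a 5-exo addition to that methide carbon forms O1–C2. The ring A phenol is para to the ester and has no para alkyl group, so an oxidant should choose ring B.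

## Retrosynthesis

**O1–C2.** Cutting this bond in 19 leads, through para-quinone methide 18, to the acyclic 2,3-diarylpropanol 17 with one stereocentre. The neighbouring cuts are less attractive: O1–C7a would need an aryl halide and a metal-mediated etherification, and C2–C3 would require both centres to be set at once. The forward reaction must oxidise ring B selectively, close a five-membered ring and place the C2 aryl group trans to the C3 substituent. The primary alcohol is carried free: it is inert to DDQ and could reach the methide carbon only through a four-membered ring, so a silyl ether and its removal are saved.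

**Phenol protection.** Triol 17 comes from bis(benzyl ether) 16 by hydrogenolysis. Benzyl is chosen for both phenols so that one operation frees them just before the oxidation, at a stage where no benzylic C–O bond of the heterocycle yet exists.

**C3 stereocentre.** Alcohol 16 is the reduction product of imide 15. Cutting the bond between the stereocentre and the ring B benzylic carbon gives arylacetyl imide 11 and benzylic bromide 13 (from alcohol 12). This is an Evans alkylation of an arylacetyl oxazolidinone with a benzylic bromide, a well-used route to 2,3-diarylpropanols. The alternative cut at the aryl–C3 bond would need an asymmetric enolate arylation, which is much less secure. The (R)-configured auxiliary 9 is required for the (R) centre.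

**Arylacetic acid.** Imide 11 is the acylation product of auxiliary 9 with acid 8 through mixed anhydride 10. Acid 8 comes from aldehyde 7, itself the ozonolysis product (via ozonide 6) of allyl arene 5.

**Ring A.** Allyl arene 5 is the benzyl ether of phenol 4, the Claisen product of allyl ether 3, made from methyl vanillate (1) and allyl bromide (2). Methyl vanillate already holds the ester, the methoxy group and the phenol in the right places, and the rearrangement can only go to the one free ortho position. Two of the three allyl carbons remain and become C3 and the hydroxymethyl carbon.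

## Roads not taken

**Alternative 1:** Ring A is cut out of the target and rebuilt by an inverse-demand [4+2] cycloaddition of methyl 3-bromocoumalate A2 with the cyclic silyl ketene acetal A3 of a trans-disubstituted butyrolactone. Loss of CO2 and trimethylsilanol should give the aromatic bromide A1 with the trans dihydrofuran intact.
- Merits: the plan is convergent, the regiochemistry is polarity-matched (the nucleophilic ketene acetal carbon meets C6 of the pyrone), and the final product is never exposed to an oxidant. In that last respect it is better than the chosen plan.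
- Weak points: A3 must carry both stereocentres in enantiopure form before the key step. The intermediate after CO2 loss can aromatise by expelling the ring oxygen instead of silanol, which opens the heterocycle. A1 still needs a bromine-to-methoxy exchange at a hindered position (for example CuI/NaOMe) and two deprotections.
- Comparison: the chosen plan starts with all three ring A substituents in place, makes one stereocentre with an auxiliary and lets it control the second.

**Alternative 2:** The C2–C3 bond is cut. The dirhodium carboxylate Rh2(R-PTTL)4 decomposes aryldiazoacetate A5, and the carbene inserts into the benzylic C–H bond of the ring B CH2–O group to give the cis dihydrobenzofuran ester A4.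
- Merits: both centres arise in one catalytic asymmetric step with good class precedent and no stoichiometric auxiliary. That is a real advantage over the chosen plan.
- Weak points: A4 is cis, so C3 must be epimerised through an ester enolate that can also expel the aryloxide and scramble C2. The C3 ester must then be reduced, which is why C5 has to be carried as bromide and converted to the methyl ester late by palladium-catalysed methoxycarbonylation. A desilylation follows.
- Comparison: the chosen plan delivers the trans isomer directly and has the C5 ester and the C3 oxidation level in place before the ring is closed.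

**Alternative 3:** Ring A and the heterocycle are formed together. Ph3PAuNTf2, a cationic monovalent gold complex, activates the ethynyl ether of furan A7; the furan adds across the alkyne and its oxygen ends as the C7 phenol of A6.
- Merits: this is the most economical ring construction of the four plans, with two rings and the C7 oxygen from one isomerisation. In complexity gained per step it is better than the chosen plan.
- Weak points: A7 needs both stereocentres set in an acyclic precursor. Its secondary benzylic ethynyl ether is prone to hydration and to retro-ene loss of ketene. The ester-bearing furan is a weakened nucleophile, and the phenol synthesis is not established for ynol ethers of this kind. A6 still needs O-methylation and two deprotections.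
- Comparison: the chosen plan uses only reaction classes with close precedent and simple, stable intermediates.

Key step: step 11

Remark: [4-(benzyloxy)-3-methoxyphenyl]methanol (12) is taken as a purchased compound (it is the NaBH4 reduction product of O-benzylvanillin). Ozonide 6 is a racemic mixture at its ring carbon and the exocyclic double bond of 18 is drawn without defined geometry; neither matters for the outcome.

## Route

Step 1
Reactants: 1 methyl vanillate (methyl 4-hydroxy-3-methoxybenzoate); 2 allyl bromide
Product: 3 methyl 3-methoxy-4-(prop-2-en-1-yloxy)benzoate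
Conditions: K2CO3, acetone, reflux
Reagents that add atoms: none
Why: Williamson ether synthesis; the phenoxide displaces bromide from the allylic halide and the ester is untouched by carbonate.

Step 2
Reactants: 3 methyl 3-methoxy-4-(prop-2-en-1-yloxy)benzoate
Product: 4 methyl 4-hydroxy-3-methoxy-5-(prop-2-en-1-yl)benzoate
Conditions: N,N-diethylaniline, 200 °C
Reagents that add atoms: none
Why: Aromatic Claisen rearrangement; the [3,3] shift can only reach the one unsubstituted ortho carbon, and tautomerisation of the dienone restores the phenol.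

Step 3
Reactants: 4 methyl 4-hydroxy-3-methoxy-5-(prop-2-en-1-yl)benzoate
Product: 5 methyl 4-(benzyloxy)-3-methoxy-5-(prop-2-en-1-yl)benzoate
Conditions: BnBr, K2CO3, DMF, 60 °C
Reagents that add atoms: benzyl bromide, BrCc1ccccc1
Why: Williamson benzylation; the benzyl ether shields the phenol from chlorite and strong base and can later be removed together with the ring B benzyl ether.

Step 4
Reactants: 5 methyl 4-(benzyloxy)-3-methoxy-5-(prop-2-en-1-yl)benzoate
Product: 7 methyl 4-(benzyloxy)-3-methoxy-5-(2-oxoethyl)benzoate, via ozonide 6 (not isolated)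
Conditions: O3, CH2Cl2, −78 °C; then PPh3, −78 °C to rt
Reagents that add atoms: ozone, [O-][O+]=O
Why: Ozonolysis by the Criegee pathway; the terminal alkene reacts far faster than the ester-deactivated arene, and PPh3 reduces ozonide 6 to the arylacetaldehyde, which is taken on crude.

Step 5
Reactants: 7 methyl 4-(benzyloxy)-3-methoxy-5-(2-oxoethyl)benzoate
Product: 8 2-[2-(benzyloxy)-3-methoxy-5-(methoxycarbonyl)phenyl]acetic acid
Conditions: NaClO2, NaH2PO4, 2-methyl-2-butene, t-BuOH/H2O, rt
Reagents that add atoms: sodium chlorite, [Na+].[O-]Cl=O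
Why: Pinnick oxidation; chlorous acid converts the aldehyde to the acid without touching benzylic positions, and the alkene scavenger removes hypochlorous acid before it can chlorinate the ring.

Step 6
Reactants: 8 2-[2-(benzyloxy)-3-methoxy-5-(methoxycarbonyl)phenyl]acetic acid; 9 (R)-4-benzyl-1,3-oxazolidin-2-one
Product: 11 methyl 4-(benzyloxy)-3-{2-[(4R)-4-benzyl-2-oxo-1,3-oxazolidin-3-yl]-2-oxoethyl}-5-methoxybenzoate, via pivalic mixed anhydride 10 (not isolated)
Conditions: PivCl, Et3N, THF, −20 °C; then LiCl, 9, −20 °C to rt
Reagents that add atoms: none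
Why: N-acylation of the oxazolidinone through a mixed anhydride with lithium chloride activation; the nucleophile attacks the unhindered arylacetyl carbonyl and not the pivaloyl one.

Step 7
Reactants: 12 [4-(benzyloxy)-3-methoxyphenyl]methanol
Product: 13 1-(benzyloxy)-4-(bromomethyl)-2-methoxybenzene
Conditions: PBr3, Et2O, 0 °C; used at once
Reagents that add atoms: phosphorus tribromide, BrP(Br)Br
Why: Bromide displaces the phosphite ester of the benzylic alcohol; the electron-rich benzylic bromide is labile and is therefore not stored.

Step 8
Reactants: 11 methyl 4-(benzyloxy)-3-{2-[(4R)-4-benzyl-2-oxo-1,3-oxazolidin-3-yl]-2-oxoethyl}-5-methoxybenzoate; 13 1-(benzyloxy)-4-(bromomethyl)-2-methoxybenzene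
Product: 15 methyl 4-(benzyloxy)-3-[(2R)-1-[(4R)-4-benzyl-2-oxo-1,3-oxazolidin-3-yl]-3-[4-(benzyloxy)-3-methoxyphenyl]-1-oxopropan-2-yl]-5-methoxybenzoate, via sodium Z-enolate 14 (not isolated)
Conditions: NaHMDS, THF, −78 °C; then 13, −78 to −40 °C
Reagents that add atoms: none
Why: Evans asymmetric alkylation; the chelated Z-enolate 14 is shielded on one face by the benzyl group of the auxiliary, so the bromide adds to the other face and gives the (R) centre that becomes C3, while allylic strain in the product hinders its re-enolisation.

Step 9
Reactants: 15 methyl 4-(benzyloxy)-3-[(2R)-1-[(4R)-4-benzyl-2-oxo-1,3-oxazolidin-3-yl]-3-[4-(benzyloxy)-3-methoxyphenyl]-1-oxopropan-2-yl]-5-methoxybenzoate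
Product: 16 methyl 4-(benzyloxy)-3-[(2R)-1-[4-(benzyloxy)-3-methoxyphenyl]-3-hydroxypropan-2-yl]-5-methoxybenzoate
Conditions: NaBH4, THF/H2O (4:1), 0 °C to rt
Reagents that add atoms: none
Why: Reductive removal of the auxiliary with borohydride in wet THF; the imide carbonyl is far more electrophilic than the electron-rich methyl benzoate, which should be left alone, and the oxazolidinone is recovered.

Step 10
Reactants: 16 methyl 4-(benzyloxy)-3-[(2R)-1-[4-(benzyloxy)-3-methoxyphenyl]-3-hydroxypropan-2-yl]-5-methoxybenzoate
Product: 17 methyl 4-hydroxy-3-[(2R)-1-hydroxy-3-(4-hydroxy-3-methoxyphenyl)propan-2-yl]-5-methoxybenzoate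
Conditions: H2 (1 atm), Pd/C, EtOAc/EtOH, rt
Reagents that add atoms: none
Why: Hydrogenolysis of both aryl benzyl ethers; the ester, the primary alcohol and the stereocentre are inert under these neutral conditions.

Step 11
Reactants: 17 methyl 4-hydroxy-3-[(2R)-1-hydroxy-3-(4-hydroxy-3-methoxyphenyl)propan-2-yl]-5-methoxybenzoate
Product: 19 curlignan, methyl (2S,3R)-2-(4-hydroxy-3-methoxyphenyl)-3-(hydroxymethyl)-7-methoxy-2,3-dihydro-1-benzofuran-5-carboxylate, via para-quinone methide 18 (not isolated)
Conditions: DDQ (1.05 equiv), 1,4-dioxane, 15 °C to rt, dark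
Reagents that add atoms: none
Why: DDQ forms a charge-transfer complex with the electron-rich ring B phenol and removes hydride (formally a proton and two electrons) from the para benzylic carbon C2, giving para-quinone methide 18 and the hydroquinone. The ring A phenol oxygen then adds to the exocyclic methide carbon in a 1,6-conjugate addition, a 5-exo-trig closure of the dihydrofuran ring driven by rearomatisation of ring B. The closest known reaction type is the DDQ-mediated oxidative cyclisation of 2-hydroxy-1,3-diarylpropanes to 4'-hydroxyflavans, together with the phenol-to-quinone-methide closure that ends the oxidative β-5 coupling of coniferyl-type phenols. C2 is controlled by C3: in the envelope-like transition state the aryl group on the methide carbon turns away from the hydroxymethyl group, and since the closure can reopen through 18 in the weakly acidic medium, the more stable trans (2S,3R) isomer should prevail. Oxidation must occur at ring B and not ring A; the para ester secures this by making the ring A phenol electron-poor and leaving it without a para alkyl hydrogen. The primary alcohol does not compete because it could reach C2 only through a four-membered ring. Over-oxidation of the product is limited by one equivalent of oxidant at or below room temperature.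

## Compound list

1 | methyl vanillate (methyl 4-hydroxy-3-methoxybenzoate) | COC(=O)c1ccc(O)c(OC)c1 | starting material
2 | allyl bromide | C=CCBr | starting material
3 | methyl 3-methoxy-4-(prop-2-en-1-yloxy)benzoate | COC(=O)c1ccc(OCC=C)c(OC)c1 | intermediate
4 | methyl 4-hydroxy-3-methoxy-5-(prop-2-en-1-yl)benzoate | COC(=O)c1cc(OC)c(O)c(CC=C)c1 | intermediate
5 | methyl 4-(benzyloxy)-3-methoxy-5-(prop-2-en-1-yl)benzoate | COC(=O)c1cc(OC)c(OCc2ccccc2)c(CC=C)c1 | intermediate
6 | methyl 4-(benzyloxy)-3-methoxy-5-[(1,2,4-trioxolan-3-yl)methyl]benzoate (ozonide, racemic at the ring carbon) | COC(=O)c1cc(OC)c(OCc2ccccc2)c(CC2OCOO2)c1 | intermediate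
7 | methyl 4-(benzyloxy)-3-methoxy-5-(2-oxoethyl)benzoate | COC(=O)c1cc(OC)c(OCc2ccccc2)c(CC=O)c1 | intermediate
8 | 2-[2-(benzyloxy)-3-methoxy-5-(methoxycarbonyl)phenyl]acetic acid | COC(=O)c1cc(OC)c(OCc2ccccc2)c(CC(=O)O)c1 | intermediate
9 | (R)-4-benzyl-1,3-oxazolidin-2-one | O=C1N[C@H](Cc2ccccc2)CO1 | starting material
10 | 2-[2-(benzyloxy)-3-methoxy-5-(methoxycarbonyl)phenyl]acetic 2,2-dimethylpropanoic anhydride | COC(=O)c1cc(OC)c(OCc2ccccc2)c(CC(=O)OC(=O)C(C)(C)C)c1 | intermediate
11 | methyl 4-(benzyloxy)-3-{2-[(4R)-4-benzyl-2-oxo-1,3-oxazolidin-3-yl]-2-oxoethyl}-5-methoxybenzoate | COC(=O)c1cc(OC)c(OCc2ccccc2)c(CC(=O)N2[C@H](Cc3ccccc3)COC2=O)c1 | intermediate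
12 | [4-(benzyloxy)-3-methoxyphenyl]methanol | COc1cc(CO)ccc1OCc1ccccc1 | starting material
13 | 1-(benzyloxy)-4-(bromomethyl)-2-methoxybenzene | COc1cc(CBr)ccc1OCc1ccccc1 | intermediate
14 | sodium Z-enolate of imide 11 | [Na+].[O-]/C(=C\c1cc(C(=O)OC)cc(OC)c1OCc1ccccc1)N1[C@H](Cc2ccccc2)COC1=O | intermediate
15 | methyl 4-(benzyloxy)-3-[(2R)-1-[(4R)-4-benzyl-2-oxo-1,3-oxazolidin-3-yl]-3-[4-(benzyloxy)-3-methoxyphenyl]-1-oxopropan-2-yl]-5-methoxybenzoate | COC(=O)c1cc(OC)c(OCc2ccccc2)c(c1)[C@@H](Cc1ccc(OCc2ccccc2)c(OC)c1)C(=O)N1[C@H](Cc2ccccc2)COC1=O | intermediate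
16 | methyl 4-(benzyloxy)-3-[(2R)-1-[4-(benzyloxy)-3-methoxyphenyl]-3-hydroxypropan-2-yl]-5-methoxybenzoate | COC(=O)c1cc(OC)c(OCc2ccccc2)c(c1)[C@@H](Cc1ccc(OCc2ccccc2)c(OC)c1)CO | intermediate
17 | methyl 4-hydroxy-3-[(2R)-1-hydroxy-3-(4-hydroxy-3-methoxyphenyl)propan-2-yl]-5-methoxybenzoate | COC(=O)c1cc(OC)c(O)c(c1)[C@@H](Cc1ccc(O)c(OC)c1)CO | intermediate
18 | methyl 4-hydroxy-3-[(2R)-1-hydroxy-3-(3-methoxy-4-oxocyclohexa-2,5-dien-1-ylidene)propan-2-yl]-5-methoxybenzoate (para-quinone methide) | COC(=O)c1cc(OC)c(O)c(c1)[C@@H](C=C1C=CC(=O)C(OC)=C1)CO | intermediate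
19 | curlignan, methyl (2S,3R)-2-(4-hydroxy-3-methoxyphenyl)-3-(hydroxymethyl)-7-methoxy-2,3-dihydro-1-benzofuran-5-carboxylate | COC(=O)c1cc(OC)c2c(c1)[C@H](CO)[C@@H](c1ccc(O)c(OC)c1)O2 | target

## Step count and risks

Total: 11 steps. Longest linear sequence: 10 steps (steps 1–6 and 8–11 from methyl vanillate); step 7 is a one-step side branch.

**Step 11 (key step).** Two things are most likely to go wrong.
- Over-oxidation: the product keeps the ring B phenol and has a C2–H flanked by oxygen, so a second hydride abstraction and loss of the C3 hydrogen would aromatise the heterocycle and erase both stereocentres.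
- Slow capture: the ester-deactivated ring A phenol may add too slowly, so that the quinone methide tautomerises by loss of the C3 hydrogen or adds the hydroquinone by-product.

The fallback generates the same quinone methide by dehydration instead of oxidation, so no oxidant meets the product. It sets out from acid 8 and returns at 19.
- Acylation of (S)-4-benzyl-1,3-oxazolidin-2-one through anhydride 10 gives methyl 4-(benzyloxy)-3-{2-[(4S)-4-benzyl-2-oxo-1,3-oxazolidin-3-yl]-2-oxoethyl}-5-methoxybenzoate F1.
- Enolisation with Bu2BOTf/i-Pr2NEt and Evans syn-aldol addition to commercial 4-(benzyloxy)-3-methoxybenzaldehyde gives the (1S,2S) aldol adduct F2. The boron enolate reacts through the non-chelated chair transition state on the face opposite to that used in the alkylation, hence the antipodal auxiliary.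
- NaBH4 in wet THF gives the (1S,2R) 1,3-diol F3.
- Neutral hydrogenolysis (H2, Pd/C, EtOAc, stopped when the benzyl ethers are consumed) gives the tetrol F4.
- A trace of TsOH in CH2Cl2/THF dehydrates the para-hydroxybenzylic alcohol to 18, which closes to 19. The carbinol configuration is lost in 18 and does not matter.

**Step 8.** The diastereomer ratio may erode through proton exchange between the acidic α-aryl product and unreacted enolate. Enolate 14 may fragment to a ketene on warming, and the ionisation-prone bromide 13 may decompose.

The fallback sets the centre by hydrogenation instead of alkylation. It sets out from acid 8 and returns at 16.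
- Perkin condensation of 8 with 4-(benzyloxy)-3-methoxybenzaldehyde (Ac2O, Et3N, 110 °C) gives (2E)-2-[2-(benzyloxy)-3-methoxy-5-(methoxycarbonyl)phenyl]-3-[4-(benzyloxy)-3-methoxyphenyl]prop-2-enoic acid F5.
- Asymmetric hydrogenation with a Ru(OAc)2(BINAP) catalyst, in the antipode that delivers the (R) acid, gives (2R)-2-[2-(benzyloxy)-3-methoxy-5-(methoxycarbonyl)phenyl]-3-[4-(benzyloxy)-3-methoxyphenyl]propanoic acid F6.
- BH3·SMe2 reduces the carboxylic acid in preference to the methyl ester and gives 16.

**Step 9.** Hydride may attack the ring carbonyl of the hindered imide and open the auxiliary. The α-aryl centre may epimerise under the basic conditions before reduction, or slow reduction may lead to partial loss of the methyl ester.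

The fallback sets out from 15 and returns at 16.
- LiSEt (from EtSH and n-BuLi, THF, 0 °C) displaces the auxiliary at the exocyclic carbonyl and gives methyl 4-(benzyloxy)-3-[(2R)-3-[4-(benzyloxy)-3-methoxyphenyl]-1-(ethylsulfanyl)-1-oxopropan-2-yl]-5-methoxybenzoate F7.
- NaBH4 in EtOH at 0 °C reduces the thioester, which is far more reactive than the benzoate, to 16.

## Further compounds

F1 | step 11 | methyl 4-(benzyloxy)-3-{2-[(4S)-4-benzyl-2-oxo-1,3-oxazolidin-3-yl]-2-oxoethyl}-5-methoxybenzoate | COC(=O)c1cc(OC)c(OCc2ccccc2)c(CC(=O)N2[C@@H](Cc3ccccc3)COC2=O)c1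
F2 | step 11 | methyl 4-(benzyloxy)-3-[(1S,2S)-3-[(4S)-4-benzyl-2-oxo-1,3-oxazolidin-3-yl]-1-[4-(benzyloxy)-3-methoxyphenyl]-1-hydroxy-3-oxopropan-2-yl]-5-methoxybenzoate | COC(=O)c1cc(OC)c(OCc2ccccc2)c(c1)[C@@H]([C@H](O)c1ccc(OCc2ccccc2)c(OC)c1)C(=O)N1[C@@H](Cc2ccccc2)COC1=O
F3 | step 11 | methyl 4-(benzyloxy)-3-[(1S,2R)-1-[4-(benzyloxy)-3-methoxyphenyl]-1,3-dihydroxypropan-2-yl]-5-methoxybenzoate | COC(=O)c1cc(OC)c(OCc2ccccc2)c(c1)[C@@H]([C@H](O)c1ccc(OCc2ccccc2)c(OC)c1)CO
F4 | step 11 | methyl 3-[(1S,2R)-1,3-dihydroxy-1-(4-hydroxy-3-methoxyphenyl)propan-2-yl]-4-hydroxy-5-methoxybenzoate | COC(=O)c1cc(OC)c(O)c(c1)[C@@H]([C@H](O)c1ccc(O)c(OC)c1)CO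
F5 | step 8 | (2E)-2-[2-(benzyloxy)-3-methoxy-5-(methoxycarbonyl)phenyl]-3-[4-(benzyloxy)-3-methoxyphenyl]prop-2-enoic acid | COC(=O)c1cc(OC)c(OCc2ccccc2)c(c1)/C(C(=O)O)=C\c1ccc(OCc2ccccc2)c(OC)c1
F6 | step 8 | (2R)-2-[2-(benzyloxy)-3-methoxy-5-(methoxycarbonyl)phenyl]-3-[4-(benzyloxy)-3-methoxyphenyl]propanoic acid | COC(=O)c1cc(OC)c(OCc2ccccc2)c(c1)[C@@H](Cc1ccc(OCc2ccccc2)c(OC)c1)C(=O)O
F7 | step 9 | methyl 4-(benzyloxy)-3-[(2R)-3-[4-(benzyloxy)-3-methoxyphenyl]-1-(ethylsulfanyl)-1-oxopropan-2-yl]-5-methoxybenzoate | COC(=O)c1cc(OC)c(OCc2ccccc2)c(c1)[C@@H](Cc1ccc(OCc2ccccc2)c(OC)c1)C(=O)SCC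
A1 | alternative 1 | methyl (2S,3R)-7-bromo-3-{[tert-butyl(dimethyl)silyl]oxymethyl}-2-[3-methoxy-4-(methoxymethoxy)phenyl]-2,3-dihydro-1-benzofuran-5-carboxylate | COC(=O)c1cc(Br)c2c(c1)[C@H](CO[Si](C)(C)C(C)(C)C)[C@@H](c1ccc(OCOC)c(OC)c1)O2
A2 | alternative 1 | methyl 3-bromo-2-oxo-2H-pyran-5-carboxylate (methyl 3-bromocoumalate) | COC(=O)C1=COC(=O)C(Br)=C1
A3 | alternative 1 | tert-butyl({(2S,3R)-2-[3-methoxy-4-(methoxymethoxy)phenyl]-5-[(trimethylsilyl)oxy]-2,3-dihydrofuran-3-yl}methoxy)dimethylsilane (cyclic silyl ketene acetal) | C[Si](C)(C)OC1=C[C@H](CO[Si](C)(C)C(C)(C)C)[C@@H](c2ccc(OCOC)c(OC)c2)O1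
A4 | alternative 2 | methyl (2S,3R)-5-bromo-2-{4-[tert-butyl(dimethyl)silyl]oxy-3-methoxyphenyl}-7-methoxy-2,3-dihydro-1-benzofuran-3-carboxylate (cis) | Brc1cc(OC)c2c(c1)[C@@H](C(=O)OC)[C@@H](c1ccc(O[Si](C)(C)C(C)(C)C)c(OC)c1)O2
A5 | alternative 2 | methyl 2-{5-bromo-2-[(4-{[tert-butyl(dimethyl)silyl]oxy}-3-methoxyphenyl)methoxy]-3-methoxyphenyl}-2-diazoacetate | COC(=O)C(=[N+]=[N-])c1cc(Br)cc(OC)c1OCc1ccc(O[Si](C)(C)C(C)(C)C)c(OC)c1
A6 | alternative 3 | methyl (2S,3R)-3-{[tert-butyl(dimethyl)silyl]oxymethyl}-7-hydroxy-2-[3-methoxy-4-(methoxymethoxy)phenyl]-2,3-dihydro-1-benzofuran-5-carboxylate | COC(=O)c1cc(O)c2c(c1)[C@H](CO[Si](C)(C)C(C)(C)C)[C@@H](c1ccc(OCOC)c(OC)c1)O2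
A7 | alternative 3 | methyl 5-[(1S,2R)-3-{[tert-butyl(dimethyl)silyl]oxy}-1-(ethynyloxy)-1-[3-methoxy-4-(methoxymethoxy)phenyl]propan-2-yl]furan-3-carboxylate | COC(=O)c1coc(c1)[C@H](CO[Si](C)(C)C(C)(C)C)[C@@H](c1ccc(OCOC)c(OC)c1)OC#C
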